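**Retrosynthetic overview**

1. Feature: ring B (C1–C2–C3–C4–C5) holds the quaternary methyl carbon C1 next to carbinol carbon C10, an oxygen at C4, and the oxygenated carbon C6 on fusion carbon C5. With C4 as ketone and C6 as ester, this is a 5-carbomethoxycyclopent-2-enone, which is a Nazarov product.
2. Last disconnections: the C10 acetate and C6 anisoate come from acylation. Ring A (seven-membered) comes from ring-closing metathesis at C8=C9, joining a C6 methallyl carbinol to a C10 vinyl carbinol ether.
3. Middle: the C4 ketone takes an isopropyl nucleophile. The C6 ester becomes an aldehyde and takes a methallyl nucleophile. C9 goes from CH2O to aldehyde to vinyl.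
4. Ring B is formed first, by 4π conrotatory closure of C1–C2 in the silyl dienone C2=C3–C4(=O)–C5=C1 (14 → 15). The C10 stereocentre steers the sense of rotation.
5. The dienone comes from methyl carbometalation of a glycerate-derived ynoate (C9, C10, C1), aldol capture by (E)-3-(trimethylsilyl)propenal (C2–C4), and oxidation. Ring order: B, then A.

Key step: step 10

Remark: daucane numbering is used (ring B = C1–C5; ring A = C1, C5, C6–C10); NAP = 2-naphthylmethyl (it tolerates the Lewis acid like a benzyl ether but leaves with DDQ beside the alkene and the esters), TBDPS = tert-butyldiphenylsilyl, TBS = tert-butyldimethylsilyl; the sense of conrotation in step 10 is a prediction from the model stated there.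

**Step 1**
Reactants: 1 methyl (S)-2,2-dimethyl-1,3-dioxolane-4-carboxylate
Product: 3 (R)-4-ethynyl-2,2-dimethyl-1,3-dioxolane, via aldehyde 2 (not isolated)
Conditions: i-Bu2AlH (1.1 equiv), CH2Cl2, −78 °C; then MeOH, K2CO3, dimethyl (1-diazo-2-oxopropyl)phosphonate, −78 °C → rt
Reagents that add atoms: dimethyl (1-diazo-2-oxopropyl)phosphonate (Ohira–Bestmann reagent), COP(=O)(OC)C(=[N+]=[N-])C(C)=O
Why: Partial ester reduction stops at the aluminium hemiacetal at −78 °C, and the released aldehyde 2 undergoes Seyferth–Gilbert homologation under K2CO3/MeOH, mild enough to leave the oxygenated stereocentre (future C10) intact.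

**Step 2**
Reactants: 3 (R)-4-ethynyl-2,2-dimethyl-1,3-dioxolane
Product: 4 (R)-but-3-yne-1,2-diol
Conditions: Dowex 50WX8 (H+ form), MeOH/H2O, rt
Reagents that add atoms: none
Why: Acid-catalysed acetal hydrolysis breaks no bond at the stereocentre.

**Step 3**
Reactants: 4 (R)-but-3-yne-1,2-diol
Product: 5 (R)-1-(tert-butyldiphenylsilyloxy)but-3-yn-2-ol
Conditions: TBDPSCl (1.0 equiv), imidazole, CH2Cl2, 0 °C
Reagents that add atoms: tert-butyl(chloro)diphenylsilane, CC(C)(C)[Si](Cl)(c1ccccc1)c1ccccc1
Why: Sterically controlled silylation places the bulky chlorosilane on the primary hydroxyl (C9–O) only.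

**Step 4**
Reactants: 5 (R)-1-(tert-butyldiphenylsilyloxy)but-3-yn-2-ol
Product: 6 (R)-NAP ether of 5
Conditions: NaH, 2-(bromomethyl)naphthalene, Bu4NI (cat.), THF, 0 °C
Reagents that add atoms: 2-(bromomethyl)naphthalene, BrCc1ccc2ccccc2c1
Why: Williamson ether synthesis in which the alkoxide rests on the more acidic propargylic oxygen, so a 1,2-shift of silicon that would create a primary alkoxide is uphill, and the iodide-activated halide traps the alkoxide at 0 °C without touching the stereocentre.

**Step 5**
Reactants: 6 (R)-NAP ether of 5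
Product: 8 methyl (R)-5-(TBDPS-oxy)-4-(NAP-oxy)pent-2-ynoate, via lithium acetylide 7 (not isolated)
Conditions: n-BuLi (1.0 equiv), THF, −78 °C; ClCO2Me, −78 → −20 °C
Reagents that add atoms: methyl chloroformate, COC(=O)Cl
Why: Deprotonation of the terminal alkyne with exactly one equivalent of base (no excess that could start a Wittig rearrangement of the NAP ether), followed by C-acylation of acetylide 7, gives the ynoate carrying C5 and C6.

**Step 6**
Reactants: 9 3-(trimethylsilyl)prop-2-yn-1-ol
Product: 10 (E)-3-(trimethylsilyl)prop-2-en-1-ol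
Conditions: NaAlH2(OCH2CH2OMe)2, Et2O, 0 °C → rt; H2O work-up
Reagents that add atoms: none
Why: Alkoxide-directed trans-hydroalumination of a propargylic alcohol followed by protonolysis gives the E vinylsilane.

**Step 7**
Reactants: 10 (E)-3-(trimethylsilyl)prop-2-en-1-ol
Product: 11 (E)-3-(trimethylsilyl)prop-2-enal
Conditions: MnO2, CH2Cl2, rt
Reagents that add atoms: none
Why: Allylic alcohol oxidation with MnO2 stops at the aldehyde and keeps the E geometry.

**Step 8**
Reactants: 8 methyl (R)-5-(TBDPS-oxy)-4-(NAP-oxy)pent-2-ynoate; 11 (E)-3-(trimethylsilyl)prop-2-enal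
Product: 13 (Z)-dienol ester (C4 carbinol epimers), via magnesium allenolate 12 (not isolated)
Conditions: MeMgBr (1.2 equiv), CuI·2LiCl (20 mol %), THF, −78 → −40 °C; then 11, −78 °C; aq. NH4Cl
Reagents that add atoms: methylmagnesium bromide, C[Mg]Br
Why: Copper-catalysed conjugate carbomagnesiation of an ynoate with aldol capture delivers methyl to C1 and lets the aldehyde attack allenolate 12 at C5 from the side of the small methyl group, so C4 ends cis to methyl and the ester cis to C10 (Z), which avoids condensing a ketone and never exposes H10 to enolising conditions; the new C4 centre is removed in step 9.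

**Step 9**
Reactants: 13 (Z)-dienol ester
Product: 14 silyl divinyl ketone ester, methyl (2Z,4R)-3-methyl-4-(NAP-oxy)-5-(TBDPS-oxy)-2-[(2E)-3-(trimethylsilyl)prop-2-enoyl]pent-2-enoate
Conditions: Dess–Martin periodinane, CH2Cl2, 0 °C → rt
Reagents that add atoms: none
Why: Dess–Martin oxidation of the bis-allylic alcohol works under near-neutral conditions that leave both alkene geometries, the vinylsilane and C10 untouched.

**Step 10**
Reactants: 14 silyl divinyl ketone ester
Product: 15 cyclopentenone β-keto ester, methyl (1R,2S)-2-methyl-2-[(1R)-1-(NAP-oxy)-2-(TBDPS-oxy)ethyl]-5-oxocyclopent-3-ene-1-carboxylate (daucane 1S,5R,10R)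
Conditions: Cu(OTf)2 (20 mol %), ClCH2CH2Cl/(CF3)2CHOH 10:1, 40 °C; aq. NaHCO3
Reagents that add atoms: none
Why: Cu(OTf)2 (divalent copper) is held by the ketone and ester oxygens in a six-membered chelate, which locks the U-shaped conformer and turns 14 into a pentadienyl cation with its electron-poor end at the disubstituted carbon C1 and its electron-rich end at the vinylsilane carbon C2. Thermal conrotatory 4π electrocyclisation bonds C1 to C2 and so closes ring B (five-membered electrocyclic closure); the closest known chemistry is the Lewis-acid Nazarov cyclisation of 2-alkylidene β-keto esters combined with silicon-directed termination. In the oxyallyl cation C3–C4–C5 the charge at C3 is β to silicon, so Me3Si departs from C2 (taken up by the fluorinated alcohol) before a Wagner–Meerwein shift from C1 can start, the alkene is placed at C2=C3 only, and the remaining enolate takes a proton at C5. C1 is set by the direction of conrotation: allylic 1,3-strain against the cis ester turns H10 into the dienone plane, the bulky and σ-donating CH2OTBDPS arm stands anti to the forming bond with the NAP-oxygen on the outside, and C2 should therefore bond to the face that makes C1 (S). C5 is an acidic β-keto ester carbon and equilibrates to the isomer with the ester trans to the large C10 arm, the relation that later becomes the trans ring fusion. The selectivities needed are closure through the geometric isomer with methyl (not C10) on the inside of the U, which is both the isomer made in step 8 and the faster-closing one if the Lewis acid scrambles the alkene, and survival of the C10 ether, whose ionisation would place a cation beside a doubly acceptor-substituted alkene.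

**Step 11**
Reactants: 15 cyclopentenone β-keto ester
Product: 16 saturated β-hydroxy ester (daucane 1S,5R,10R; C4 epimers)
Conditions: NiCl2·6H2O (0.3 equiv), NaBH4 (excess), MeOH, −20 → 0 °C
Reagents that add atoms: none
Why: Nickel boride conjugate reduction saturates C2=C3 and borohydride reduces the C4 ketone without hydrogenolysis of the NAP ether, which also dismantles the β-keto ester that an isopropyl organometallic would merely deprotonate at C5; C5 keeps its trans configuration.

**Step 12**
Reactants: 16 saturated β-hydroxy ester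
Product: 17 1,3-diol with C6 as CH2OH (daucane 1S,5S,10R; C4 epimers)
Conditions: LiAlH4, THF, 0 °C
Reagents that add atoms: none
Why: Hydride reduction of the ester to the primary alcohol leaves silyl and NAP ethers intact at 0 °C.

**Step 13**
Reactants: 17 1,3-diol
Product: 18 C6 TBS ether (C4 epimers)
Conditions: TBSCl (1.05 equiv), imidazole, CH2Cl2, 0 °C
Reagents that add atoms: tert-butyl(chloro)dimethylsilane, CC(C)(C)[Si](C)(C)Cl
Why: Selective silylation in which the primary C6 hydroxyl reacts far faster than the secondary ring hydroxyl.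

**Step 14**
Reactants: 18 C6 TBS ether
Product: 19 cyclopentanone, (2S,3S)-2-(TBS-oxymethyl)-3-methyl-3-[(1R)-1-(NAP-oxy)-2-(TBDPS-oxy)ethyl]cyclopentan-1-one
Conditions: Dess–Martin periodinane, CH2Cl2, rt
Reagents that add atoms: none
Why: Dess–Martin oxidation merges both C4 epimers into one ketone under non-basic conditions, so the β-silyloxy group is not eliminated and C5 stays in its favoured trans configuration.

**Step 15**
Reactants: 19 cyclopentanone
Product: 20 isopropyl carbinol (daucane 1S,4R,5S,10R)
Conditions: i-PrMgCl, LaCl3·2LiCl (1 equiv), THF, 0 °C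
Reagents that add atoms: isopropylmagnesium chloride, CC(C)[Mg]Cl
Why: Grignard 1,2-addition made non-basic by LaCl3·2LiCl suppresses enolisation, β-elimination and β-hydride reduction, and the reagent should come from the ring face opposite to the adjacent C5 CH2OTBS arm and the pseudoaxial C1 methyl, giving the (4R) carbinol with OH cis to both.

**Step 16**
Reactants: 20 isopropyl carbinol
Product: 21 C4,C6-diol (daucane 1S,4R,5S,10R)
Conditions: PPTS (cat.), MeOH, rt
Reagents that add atoms: none
Why: Acid-catalysed methanolysis cleaves the primary TBS ether much faster than the TBDPS ether and is too mild to ionise the tertiary alcohol.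

**Step 17**
Reactants: 21 C4,C6-diol
Product: 22 β-hydroxy aldehyde with C6 as CHO (daucane 1S,4R,5R,10R)
Conditions: Dess–Martin periodinane, CH2Cl2, 0 °C
Reagents that add atoms: none
Why: Dess–Martin oxidation of the primary alcohol leaves the tertiary hydroxyl alone, and the absence of base avoids retro-aldol cleavage and dehydration.

**Step 18**
Reactants: 22 β-hydroxy aldehyde
Product: 23 (6S)-methallyl carbinol (daucane 1S,4R,5S,6S,10R)
Conditions: 2-methylallylmagnesium chloride (3 equiv), Et2O/THF, −78 °C
Reagents that add atoms: 2-methylallylmagnesium chloride, C=C(C)C[Mg]Cl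
Why: Chelation-controlled (Cram-chelate type) Grignard addition in which the first equivalent makes the C4 magnesium alkoxide, this ties the cis C6 aldehyde oxygen into a six-membered chelate, one carbonyl face is then covered by the cis C1 methyl, and the methallyl group should enter from the open face to give (6S).

**Step 19**
Reactants: 23 (6S)-methallyl carbinol
Product: 24 C6 4-methoxybenzoate
Conditions: 4-MeOC6H4COCl, DMAP, Et3N, CH2Cl2, rt
Reagents that add atoms: 4-methoxybenzoyl chloride, COc1ccc(cc1)C(=O)Cl
Why: DMAP-catalysed acylation takes place at the secondary C6 hydroxyl because the tertiary C4 hydroxyl flanked by isopropyl is too hindered.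

**Step 20**
Reactants: 24 C6 4-methoxybenzoate
Product: 25 C9 primary alcohol
Conditions: Bu4NF, AcOH, THF, rt
Reagents that add atoms: none
Why: Fluoride desilylation buffered with acetic acid removes the TBDPS group without ester cleavage or acyl migration.

**Step 21**
Reactants: 25 C9 primary alcohol
Product: 26 C9 aldehyde (10R)
Conditions: Dess–Martin periodinane, CH2Cl2, 0 °C
Reagents that add atoms: none
Why: Dess–Martin oxidation under non-basic conditions keeps the α-oxygenated centre C10 from epimerising.

**Step 22**
Reactants: 26 C9 aldehyde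
Product: 27 diene with C9 vinyl and C8 isopropenyl ends (daucane 1S,4R,5S,6S,10S)
Conditions: Ph3PCH3Br, KN(SiMe3)2, THF, 0 °C; then 26, −78 → 0 °C
Reagents that add atoms: methyltriphenylphosphonium bromide, C[P+](c1ccccc1)(c1ccccc1)c1ccccc1.[Br-]
Why: Wittig methylenation of the aldehyde is much faster at low temperature than attack on the electron-rich aryl ester or enolisation at the hindered C10.

**Step 23**
Reactants: 27 diene
Product: 28 trans-fused hydroazulene C10 NAP ether
Conditions: second-generation Grubbs catalyst (10 mol %), toluene (2 mM), 80 °C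
Reagents that add atoms: none
Why: Ring-closing metathesis in which the catalyst loads on the monosubstituted C9 vinyl group and closes on the 1,1-disubstituted methallyl alkene, ethylene loss drives formation of the trisubstituted C8=C9 bond of seven-membered ring A, and the trans arms on ring B give the trans fusion with no stereocentre touched.

**Step 24**
Reactants: 28 hydroazulene C10 NAP ether
Product: 29 C10 allylic alcohol
Conditions: DDQ (1.3 equiv), CH2Cl2/pH 7 buffer, 0 °C → rt
Reagents that add atoms: none
Why: Oxidative ether cleavage with DDQ oxidises the electron-rich naphthylmethyl group to an oxocarbenium ion that water hydrolyses, while the alkene, the acceptor-substituted anisoyl ring and the tertiary alcohol stay inert.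

**Step 25**
Reactants: 29 C10 allylic alcohol
Product: 30 target CNP0256979.3
Conditions: Ac2O (1.5 equiv), DMAP (cat.), pyridine, 0 °C → rt
Reagents that add atoms: acetic anhydride, CC(=O)OC(C)=O
Why: DMAP-catalysed acetylation reaches the secondary C10 hydroxyl with retention, and the far more hindered tertiary C4 hydroxyl stays free.

**Compound list**

1 | methyl (S)-2,2-dimethyl-1,3-dioxolane-4-carboxylate | COC(=O)[C@@H]1COC(C)(C)O1 | starting material
2 | (S)-2,2-dimethyl-1,3-dioxolane-4-carbaldehyde | O=C[C@@H]1COC(C)(C)O1 | intermediate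
3 | (R)-4-ethynyl-2,2-dimethyl-1,3-dioxolane | C#C[C@@H]1COC(C)(C)O1 | intermediate
4 | (R)-but-3-yne-1,2-diol | C#C[C@@H](O)CO | intermediate
5 | (R)-1-(tert-butyldiphenylsilyloxy)but-3-yn-2-ol | C#C[C@@H](O)CO[Si](c1ccccc1)(c1ccccc1)C(C)(C)C | intermediate
6 | (R)-NAP ether of 5 | C#C[C@@H](OCc1ccc2ccccc2c1)CO[Si](c1ccccc1)(c1ccccc1)C(C)(C)C | intermediate
7 | lithium acetylide of 6 | [Li]C#C[C@@H](OCc1ccc2ccccc2c1)CO[Si](c1ccccc1)(c1ccccc1)C(C)(C)C | intermediate
8 | methyl (R)-5-(TBDPS-oxy)-4-(NAP-oxy)pent-2-ynoate | COC(=O)C#C[C@@H](OCc1ccc2ccccc2c1)CO[Si](c1ccccc1)(c1ccccc1)C(C)(C)C | intermediate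
9 | 3-(trimethylsilyl)prop-2-yn-1-ol | C[Si](C)(C)C#CCO | starting material
10 | (E)-3-(trimethylsilyl)prop-2-en-1-ol | C[Si](C)(C)/C=C/CO | intermediate
11 | (E)-3-(trimethylsilyl)prop-2-enal | C[Si](C)(C)/C=C/C=O | intermediate
12 | bromomagnesium allenolate from 8 and MeMgBr | COC(O[Mg]Br)=C=C(C)[C@@H](OCc1ccc2ccccc2c1)CO[Si](c1ccccc1)(c1ccccc1)C(C)(C)C | intermediate
13 | methyl (2Z,4R)-2-[(2E)-1-hydroxy-3-(trimethylsilyl)prop-2-enyl]-3-methyl-4-(NAP-oxy)-5-(TBDPS-oxy)pent-2-enoate (carbinol epimers) | COC(=O)/C(C(O)/C=C/[Si](C)(C)C)=C(/C)[C@@H](OCc1ccc2ccccc2c1)CO[Si](c1ccccc1)(c1ccccc1)C(C)(C)C | intermediate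
14 | silyl divinyl ketone ester (2Z,4R; 2'E) | COC(=O)/C(C(=O)/C=C/[Si](C)(C)C)=C(/C)[C@@H](OCc1ccc2ccccc2c1)CO[Si](c1ccccc1)(c1ccccc1)C(C)(C)C | intermediate
15 | cyclopentenone β-keto ester (daucane 1S,5R,10R) | COC(=O)[C@H]1C(=O)C=C[C@]1(C)[C@@H](OCc1ccc2ccccc2c1)CO[Si](c1ccccc1)(c1ccccc1)C(C)(C)C | intermediate
16 | saturated β-hydroxy ester (C4 epimers) | COC(=O)[C@H]1C(O)CC[C@]1(C)[C@@H](OCc1ccc2ccccc2c1)CO[Si](c1ccccc1)(c1ccccc1)C(C)(C)C | intermediate
17 | 1,3-diol (C4 epimers) | OC[C@H]1C(O)CC[C@]1(C)[C@@H](OCc1ccc2ccccc2c1)CO[Si](c1ccccc1)(c1ccccc1)C(C)(C)C | intermediate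
18 | C6 TBS ether (C4 epimers) | CC(C)(C)[Si](C)(C)OC[C@H]1C(O)CC[C@]1(C)[C@@H](OCc1ccc2ccccc2c1)CO[Si](c1ccccc1)(c1ccccc1)C(C)(C)C | intermediate
19 | C4 cyclopentanone (daucane 1S,5S,10R) | CC(C)(C)[Si](C)(C)OC[C@H]1C(=O)CC[C@]1(C)[C@@H](OCc1ccc2ccccc2c1)CO[Si](c1ccccc1)(c1ccccc1)C(C)(C)C | intermediate
20 | isopropyl carbinol (daucane 1S,4R,5S,10R) | CC(C)(C)[Si](C)(C)OC[C@H]1[C@](O)(C(C)C)CC[C@]1(C)[C@@H](OCc1ccc2ccccc2c1)CO[Si](c1ccccc1)(c1ccccc1)C(C)(C)C | intermediate
21 | C4,C6-diol | OC[C@H]1[C@](O)(C(C)C)CC[C@]1(C)[C@@H](OCc1ccc2ccccc2c1)CO[Si](c1ccccc1)(c1ccccc1)C(C)(C)C | intermediate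
22 | C6 β-hydroxy aldehyde (daucane 1S,4R,5R,10R) | O=C[C@H]1[C@](O)(C(C)C)CC[C@]1(C)[C@@H](OCc1ccc2ccccc2c1)CO[Si](c1ccccc1)(c1ccccc1)C(C)(C)C | intermediate
23 | (6S)-methallyl carbinol | C=C(C)C[C@H](O)[C@H]1[C@](O)(C(C)C)CC[C@]1(C)[C@@H](OCc1ccc2ccccc2c1)CO[Si](c1ccccc1)(c1ccccc1)C(C)(C)C | intermediate
24 | C6 4-methoxybenzoate | C=C(C)C[C@H](OC(=O)c1ccc(OC)cc1)[C@H]1[C@](O)(C(C)C)CC[C@]1(C)[C@@H](OCc1ccc2ccccc2c1)CO[Si](c1ccccc1)(c1ccccc1)C(C)(C)C | intermediate
25 | C9 primary alcohol | C=C(C)C[C@H](OC(=O)c1ccc(OC)cc1)[C@H]1[C@](O)(C(C)C)CC[C@]1(C)[C@@H](OCc1ccc2ccccc2c1)CO | intermediate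
26 | C9 aldehyde | C=C(C)C[C@H](OC(=O)c1ccc(OC)cc1)[C@H]1[C@](O)(C(C)C)CC[C@]1(C)[C@@H](OCc1ccc2ccccc2c1)C=O | intermediate
27 | metathesis diene (daucane 1S,4R,5S,6S,10S) | C=C(C)C[C@H](OC(=O)c1ccc(OC)cc1)[C@H]1[C@](O)(C(C)C)CC[C@]1(C)[C@@H](OCc1ccc2ccccc2c1)C=C | intermediate
28 | trans-hydroazulene C10 NAP ether | COc1ccc(C(=O)O[C@H]2CC(C)=C[C@H](OCc4ccc5ccccc5c4)[C@@]3(C)CC[C@@](O)(C(C)C)[C@H]23)cc1 | intermediate
29 | C10 allylic alcohol | COc1ccc(C(=O)O[C@H]2CC(C)=C[C@H](O)[C@@]3(C)CC[C@@](O)(C(C)C)[C@H]23)cc1 | intermediate
30 | CNP0256979.3 (daucane 1S,4R,5S,6S,10S) | COc1ccc(C(=O)O[C@H]2CC(C)=C[C@H](OC(C)=O)[C@@]3(C)CC[C@@](O)(C(C)C)[C@H]23)cc1 | target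

**Step count**

Total step count: 25. Longest linear sequence: 23 steps (1 → 30 through steps 1–5 and 8–25); steps 6–7 form the two-step side branch.

**Steps most likely to fail**

**Step 10 (key step).**
- What may go wrong: the C1–C10 bond can rotate, so both senses of conrotation may compete (poor torquoselectivity). The crowded terminus may also close so slowly that protodesilylation of the vinylsilane overtakes cyclisation.
- Fallback: make the acyclic controller part of a ring, setting out from 14.
- HF·pyridine (THF, then catalytic camphorsulfonic acid) frees the C9 hydroxyl. This closes on the cis ester to give the δ-lactone dienone F1.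
- In the half-chair of F1, the neighbouring C1 methyl pushes the C10 NAP-oxy group pseudoaxial, where it covers one face of C1. Steric shielding and bond formation anti to the C–O bond then point the same way, towards the same (1S) centre.
- Cu(OTf)2 should close F1 to the bicyclic β-keto lactone F2.
- DMAP-catalysed exchange with methanol (toluene, 80 °C), the usual transesterification of β-keto esters, opens F2 to the hydroxy β-keto ester F3, in which C5 re-equilibrates.
- TBDPSCl/imidazole then brings the material back to the route at 15.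

**Step 18.**
- What may go wrong: allyl-type Grignard reagents add so fast that the chelate may not decide the face of attack (poor facial selectivity at C6).
- Fallback: move from substrate control to reagent control at the ketone stage, setting out from 22.
- The unselective addition product is a mixture of 23 and the (6R)-methallyl carbinol F4. Dess–Martin periodinane oxidises it to the β-hydroxy ketone F5.
- F5 is reduced by Corey–Bakshi–Shibata reduction with (R)-Me-CBS oxazaborolidine and catecholborane (toluene, −78 °C). Catecholborane spares the 1,1-disubstituted alkene. Ring carbon C5 acts as the large group and the methallyl CH2 as the small group.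
- The route is rejoined at 23.

**Step 23.**
- What may go wrong: slow initiation at the C9 vinyl group, which is flanked by the ether carbon C10 and quaternary C1, may let dimerisation or alkene isomerisation compete with ring closure.
- Fallback: relay ring-closing metathesis, setting out from 26.
- A Wittig reaction with the ylide from hex-5-enyltriphenylphosphonium bromide gives the relay triene F6.
- The catalyst loads on the unhindered terminal alkene and expels cyclopentene. This places ruthenium directly on C9, which then closes on the methallyl alkene.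
- The route is rejoined at 28.

**Further compounds**

F1 | step 10 | δ-lactone dienone, (5R)-4-methyl-5-(NAP-oxy)-3-[(E)-3-(trimethylsilyl)acryloyl]-5,6-dihydro-2H-pyran-2-one | O=C1OC[C@H](OCc2ccc3ccccc3c2)C(C)=C1C(=O)/C=C/[Si](C)(C)C
F2 | step 10 | bicyclic β-keto lactone (C1 S, C10 R; C5 epimerisable) | O=C1OC[C@H](OCc2ccc3ccccc3c2)[C@@]2(C)C=CC(=O)C12
F3 | step 10 | hydroxy β-keto ester (15 without TBDPS) | COC(=O)[C@H]1C(=O)C=C[C@]1(C)[C@@H](OCc1ccc2ccccc2c1)CO
F4 | step 18 | (6R)-methallyl carbinol (C6 epimer of 23) | C=C(C)C[C@@H](O)[C@H]1[C@](O)(C(C)C)CC[C@]1(C)[C@@H](OCc1ccc2ccccc2c1)CO[Si](c1ccccc1)(c1ccccc1)C(C)(C)C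
F5 | step 18 | β-hydroxy ketone (C6 ketone) | C=C(C)CC(=O)[C@H]1[C@](O)(C(C)C)CC[C@]1(C)[C@@H](OCc1ccc2ccccc2c1)CO[Si](c1ccccc1)(c1ccccc1)C(C)(C)C
F6 | step 23 | relay triene (Z-hepta-1,6-dienyl arm on C10) | C=C(C)C[C@H](OC(=O)c1ccc(OC)cc1)[C@H]1[C@](O)(C(C)C)CC[C@]1(C)[C@@H](OCc1ccc2ccccc2c1)/C=C\CCCC=C
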